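**Retrosynthetic overview**
1. Feature: C8 of ring A carries C1''H2–C2''H[C8''(CH3)=C9''H2]–C3''H2–C4''H=C5''(CH3)2. With boron in place of C1'', the C2''/C3'' pair is the R–CH(B)–CH2–R' unit that a vinylboron ate complex leaves after taking up a migrating group and an electrophile.
2. C8–C1'': B-alkyl Suzuki–Miyaura coupling of the lavandulyl pinacol boronate with 8-iodomorin pentakis(methoxymethyl) ether, followed by acetal removal.
3. C1''–C2'': Matteson insertion of CH2 into the C2''–B bond, with retention.
4. C2''–C8'' and C3''–C4'': one enantioselective three-component conjunctive coupling of isopropenylboronate, vinylmagnesium bromide and 1-bromo-2-methylpropene. It sets C2'', the only stereocentre.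
5. Rings: none is formed. Rings A, B and C come with morin, which is iodinated at C8 while ring B is deactivated as its acetates and only 7-OH is free.

Key step: step 1

Remark on descriptors: the target is (2''R). The same spatial arrangement is (S) in both boronates, because boron, or CH2B, ranks below C3'' in the CIP order.
Assumption: the (Rp,Rp) antipode of the ferrocenyl bisphosphine is taken as the one that gives the (S)-allylic boronate, by analogy with the known sense of induction of this ligand family. Its mirror image is equally available.

**Step 1**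
Reactants: 1 isopropenylboronic acid pinacol ester; 2 vinylmagnesium bromide; 3 1-bromo-2-methylprop-1-ene
Product: 5 (S)-2-(2,6-dimethylhepta-1,5-dien-3-yl)-4,4,5,5-tetramethyl-1,3,2-dioxaborolane, via bis(alkenyl)borate 4 (not isolated)
Conditions: 2 (1.0 equiv) added to 1, THF, 0 °C to rt; then NaOTf (3 equiv), Pd(OAc)2 (2 mol %), (Rp,Rp)-MandyPhos = 1,1'-bis[bis(3,5-dimethylphenyl)phosphino]-2,2'-bis[(dimethylamino)(phenyl)methyl]ferrocene (2.4 mol %), 3 (1.2 equiv), THF/DMSO, 60 °C
Reagents that add atoms: none
Why: Oxidative addition of 3 to zerovalent palladium and removal of bromide by NaOTf give a cationic 2-methylprop-1-enyl complex of divalent palladium that binds the unsubstituted vinyl group of 4; isopropenyl then shifts from boron to the vinyl α-carbon anti to the metal (C2''–C8''), palladium takes C3'', and reductive elimination forms C3''–C4''. The closest known reaction type is the palladium-catalysed enantioselective conjunctive cross-coupling of bis(alkenyl)borates to α-chiral allylic boronates, in its Grignard/NaOTf variant that accepts C(sp2) bromides. No ring is closed. C2'' is the only new stereocentre; the chiral bisphosphine fixes which vinyl face lies on palladium, and the anti-periplanar shift translates that face into the (S)-boronate. Two selectivities are needed: acceptor versus migrating alkene, secured because palladium binds the free CH=CH2 far better than the 1,1-disubstituted isopropenyl group, and metallate shift versus direct alkenyl transfer, secured by the wide-bite-angle ligand, the non-coordinating triflate and the pinacol ligand on boron.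

**Step 2**
Reactants: 5 (S)-allylic boronate
Product: 7 (S)-4,4,5,5-tetramethyl-2-[5-methyl-2-(prop-1-en-2-yl)hex-4-en-1-yl]-1,3,2-dioxaborolane (lavandulyl pinacol boronate), via chloromethyl borate 6 (not isolated)
Conditions: BrCH2Cl (2.5 equiv), n-BuLi (2.2 equiv), THF, −78 °C to rt
Reagents that add atoms: bromochloromethane, ClCBr
Why: Matteson homologation, in which LiCH2Cl generated in the presence of 5 adds to boron and, on warming, C2'' shifts from boron to CH2 with loss of chloride, so C1'' is inserted with retention at C2''.

**Step 3**
Reactants: 8 morin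
Product: 9 morin pentaacetate
Conditions: Ac2O (10 equiv), DMAP (cat.), pyridine, rt
Reagents that add atoms: acetic anhydride, CC(=O)OC(C)=O
Why: Exhaustive O-acylation under nucleophilic catalysis, which also acetylates the chelated 5-OH and lowers the electron density of both aromatic rings ahead of the site-selective steps.

**Step 4**
Reactants: 9 morin pentaacetate
Product: 10 3,5,2',4'-tetra-O-acetylmorin (7-OH free)
Conditions: PhSH (1.5 equiv), imidazole (0.5 equiv), NMP, 0 °C to rt
Reagents that add atoms: none
Why: Chemoselective thiolysis of an aryl ester, a known way to free only 7-OH in peracylated flavones and flavonols, since the 7-acetate is the ester of the most acidic phenol (para to the C4 carbonyl) and so has the best leaving group.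

**Step 5**
Reactants: 10 3,5,2',4'-tetra-O-acetylmorin
Product: 11 3,5,2',4'-tetra-O-acetyl-8-iodomorin
Conditions: NIS (1.05 equiv), TFA (0.2 equiv), MeCN, 0 °C to rt, dark
Reagents that add atoms: N-iodosuccinimide, O=C1CCC(=O)N1I
Why: Electrophilic aromatic iodination of a phenol, directed to ring A because only it bears a free OH while ring B has two weakly donating acetoxy groups, and directed to C8 rather than C6 because 7-hydroxychromones react at C8 (higher C7–C8 bond order) and C6 is crowded by the 5-acetoxy group.

**Step 6**
Reactants: 11 3,5,2',4'-tetra-O-acetyl-8-iodomorin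
Product: 12 8-iodomorin
Conditions: NH3 (7 M in MeOH), 0 °C to rt, Ar
Reagents that add atoms: none
Why: Aminolysis of aryl and enol acetates, which is fast at or below room temperature and leaves the aryl iodide alone, run without air because the flavonol anion is easily oxidised.

**Step 7**
Reactants: 12 8-iodomorin
Product: 13 8-iodomorin 3,5,7,2',4'-pentakis(methoxymethyl) ether
Conditions: NaH (7 equiv), MOMCl (7 equiv), DMF, 0 °C to rt, Ar
Reagents that add atoms: chloromethyl methyl ether, COCCl
Why: Williamson-type O-alkylation of the penta-anion with a hard electrophile, in which the strong base also breaks the 5-OH/C4=O chelate, giving acetals that withstand the aqueous base of step 8 and can later be removed without reduction or strong Lewis acid.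

**Step 8**
Reactants: 7 lavandulyl pinacol boronate (1.5 equiv); 13 8-iodomorin pentakis(methoxymethyl) ether
Product: 14 (2''R)-kushenol C pentakis(methoxymethyl) ether
Conditions: Pd(OAc)2 (5 mol %), RuPhos (10 mol %), K3PO4 (3 equiv), toluene/H2O (10:1), 85 °C
Reagents that add atoms: none
Why: B-alkyl Suzuki–Miyaura coupling of a primary alkyl pinacol boronate with an aryl iodide, in which the weak C8–I bond adds readily to zerovalent palladium, phosphate and water form the transferable hydroxyborate, and the bulky electron-rich biaryl phosphine speeds reductive elimination past β-hydride loss at C2'', which is not a reacting centre and keeps its configuration.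

**Step 9**
Reactants: 14 (2''R)-kushenol C pentakis(methoxymethyl) ether
Product: 15 kushenol C
Conditions: HCl (1.25 M in MeOH), MeOH/THF, 40 °C, stopped when the last acetal is gone
Reagents that add atoms: none
Why: Acid-catalysed transacetalisation of the five methoxymethyl ethers to methanol, in which each acetal ionises through an oxocarbenium ion far faster than the 1,1-di- and trisubstituted alkenes are protonated in dilute methanolic acid, so the diene, the free 7-OH next to it and C2'' should survive.

**Compound list**
1 | isopropenylboronic acid pinacol ester | C=C(C)B1OC(C)(C)C(C)(C)O1 | starting material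
2 | vinylmagnesium bromide | C=C[Mg]Br | starting material
3 | 1-bromo-2-methylprop-1-ene | CC(C)=CBr | starting material
4 | bromomagnesium isopropenyl(vinyl)(pinacolato)borate | C=C[B-]1(C(C)=C)OC(C)(C)C(C)(C)O1.[Mg+2].[Br-] | intermediate
5 | (S)-2-(2,6-dimethylhepta-1,5-dien-3-yl)-4,4,5,5-tetramethyl-1,3,2-dioxaborolane | C=C(C)[C@H](CC=C(C)C)B1OC(C)(C)C(C)(C)O1 | intermediate
6 | lithium (S)-chloromethyl(2,6-dimethylhepta-1,5-dien-3-yl)(pinacolato)borate | C=C(C)[C@H](CC=C(C)C)[B-]1(CCl)OC(C)(C)C(C)(C)O1.[Li+] | intermediate
7 | (S)-lavandulyl pinacol boronate | C=C(C)[C@H](CC=C(C)C)CB1OC(C)(C)C(C)(C)O1 | intermediate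
8 | morin | O=c1c(O)c(-c2ccc(O)cc2O)oc2cc(O)cc(O)c12 | starting material
9 | morin pentaacetate | O=c1c(OC(C)=O)c(-c2ccc(OC(C)=O)cc2OC(C)=O)oc2cc(OC(C)=O)cc(OC(C)=O)c12 | intermediate
10 | 3,5,2',4'-tetra-O-acetylmorin | O=c1c(OC(C)=O)c(-c2ccc(OC(C)=O)cc2OC(C)=O)oc2cc(O)cc(OC(C)=O)c12 | intermediate
11 | 3,5,2',4'-tetra-O-acetyl-8-iodomorin | O=c1c(OC(C)=O)c(-c2ccc(OC(C)=O)cc2OC(C)=O)oc2c(I)c(O)cc(OC(C)=O)c12 | intermediate
12 | 8-iodomorin | O=c1c(O)c(-c2ccc(O)cc2O)oc2c(I)c(O)cc(O)c12 | intermediate
13 | 8-iodomorin 3,5,7,2',4'-pentakis(methoxymethyl) ether | O=c1c(OCOC)c(-c2ccc(OCOC)cc2OCOC)oc2c(I)c(OCOC)cc(OCOC)c12 | intermediate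
14 | (2''R)-kushenol C pentakis(methoxymethyl) ether | C=C(C)[C@H](CC=C(C)C)Cc1c(OCOC)cc(OCOC)c2c(=O)c(OCOC)c(-c3ccc(OCOC)cc3OCOC)oc12 | intermediate
15 | kushenol C, (2''R) | C=C(C)[C@H](CC=C(C)C)Cc1c(O)cc(O)c2c(=O)c(O)c(-c3ccc(O)cc3O)oc12 | target

**Total step count:** 9. **Longest linear sequence:** 7 (steps 3 to 9, from morin).

**Steps most likely to fail**

Risk 1, step 8.
- What may go wrong: transfer of the β-branched primary alkyl group from the pinacol boronate to an arylpalladium flanked by two oxygen substituents may be slow. Protodeiodination, β-hydride loss towards a conjugated diene, or Heck-type insertion of the pendant alkenes could then take over.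
- Fallback: it sets out from 7 and 11 and comes back at 15. It replaces the basic boron coupling by a base-free zinc coupling on the ester-protected core.
- Zinc reagent: oxidation of 7 with NaBO3·4H2O (THF/H2O) gives (S)-lavandulol F1, and I2/PPh3/imidazole converts it into (S)-lavandulyl iodide F2. Iodine–lithium exchange (t-BuLi, 2 equiv, Et2O/pentane, −78 °C) gives lavandulyllithium F3, which ZnBr2 turns into lavandulylzinc bromide F4.
- Coupling partner: Ac2O/pyridine caps the 7-OH of 11 to give 8-iodomorin pentaacetate F5.
- Union and release: Negishi coupling of F4 with F5 (Pd(OAc)2, SPhos, THF, rt to 50 °C) tolerates the esters and benefits from the more electron-poor iodide. It gives kushenol C pentaacetate F6, and NH3 in MeOH, as in step 6, releases 15. This end game also avoids any acid treatment.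

Risk 2, step 1.
- What may go wrong: ate-complex formation from the Grignard reagent may be incomplete, bromide may inhibit the cationic palladium, an alkenyl group may transfer directly from boron, or facial selectivity may erode.
- Fallback: it sets out from 1 and comes back at 5. It uses reagent-controlled lithiation–borylation in place of catalysis.
- Sequence: 4-methylpent-3-en-1-ol and N,N-diisopropylcarbamoyl chloride (Et3N, reflux) give 4-methylpent-3-enyl N,N-diisopropylcarbamate F7. s-BuLi/(+)-sparteine (Et2O, −78 °C) removes the pro-R α-hydrogen to give the configurationally stable (R)-α-lithio carbamate F8. Compound 1 adds with retention to give the carbamoyloxyalkyl borate F9.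
- Stereochemical outcome: warming F9 with MgBr2·OEt2 drives the 1,2-shift of isopropenyl with inversion and loss of the carbamate, which gives (S)-5.

Risk 3, step 5.
- What may go wrong: attack at C6, or double iodination of ring A, may compete with clean substitution at C8.
- Fallback: it sets out from 8 and comes back at 13. It replaces control by the free 7-OH with control by the 5-O-alkyl group.
- Sequence: NaH/MOMCl (DMF, 0 °C to rt) converts morin into morin pentakis(methoxymethyl) ether F10. NIS in DMF at rt under neutral conditions then relies on the known preference of fully O-alkylated 5,7-dioxygenated flavones for iodination at C8.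
- Why it is not the first choice: it is three steps shorter, but ring B is then an activated resorcinol diether and may compete.

**Further compounds**
F1 | step 8 | (S)-lavandulol | C=C(C)[C@H](CC=C(C)C)CO
F2 | step 8 | (S)-lavandulyl iodide | C=C(C)[C@H](CC=C(C)C)CI
F3 | step 8 | (S)-lavandulyllithium | C=C(C)[C@H](CC=C(C)C)C[Li]
F4 | step 8 | (S)-lavandulylzinc bromide | C=C(C)[C@H](CC=C(C)C)C[Zn]Br
F5 | step 8 | 8-iodomorin pentaacetate | O=c1c(OC(C)=O)c(-c2ccc(OC(C)=O)cc2OC(C)=O)oc2c(I)c(OC(C)=O)cc(OC(C)=O)c12
F6 | step 8 | (2''R)-kushenol C pentaacetate | C=C(C)[C@H](CC=C(C)C)Cc1c(OC(C)=O)cc(OC(C)=O)c2c(=O)c(OC(C)=O)c(-c3ccc(OC(C)=O)cc3OC(C)=O)oc12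
F7 | step 1 | 4-methylpent-3-enyl N,N-diisopropylcarbamate | CC(C)=CCCOC(=O)N(C(C)C)C(C)C
F8 | step 1 | (R)-1-lithio-4-methylpent-3-enyl N,N-diisopropylcarbamate | CC(C)=CC[C@H](OC(=O)N(C(C)C)C(C)C)[Li]
F9 | step 1 | lithium (R)-[1-(diisopropylcarbamoyloxy)-4-methylpent-3-enyl](isopropenyl)(pinacolato)borate | CC(C)=CC[C@H](OC(=O)N(C(C)C)C(C)C)[B-]1(C(C)=C)OC(C)(C)C(C)(C)O1.[Li+]
F10 | step 5 | morin pentakis(methoxymethyl) ether | O=c1c(OCOC)c(-c2ccc(OCOC)cc2OCOC)oc2cc(OCOC)cc(OCOC)c12
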